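The constants were drawn at random within sensible limits; the flask was simulated.

Amounts here are fractions of the charged solid substrate.

| flask | solid substrate | temperature | time | remark |
|---|---|---|---|---|
| spring | 0.19 M | 60 °C | 4.0 h |  |
| summer | 0.19 M |  | 4.0 h | at 100 °C until 3.0 h, from then on at 60 °C |
| autumn | 0.19 M | 80 °C | 4.0 h |  |
| dawn | 0.19 M | 100 °C | 4.0 h |  |

    solid substrate ⇌ starting material, rate k1*(cs1 - [starting material]) while solid is left; crystals form when [starting material] > cs1 (cs1 = 0.14 M, k1 = 0.0071 /min)
    target → over-reaction product (k2 = 0.0046 /min, Ea2 = 113 kJ/mol)
    2 starting material → self-condensation product (k3 = 0.12 /M/min, Ea3 = 66.0 kJ/mol)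
    starting material ⇌ target (K4 = 1.4, k4 = 0.0092 /min, Ea4 = 113 kJ/mol, ΔH4 = −38.0 kJ/mol)
    target ⇌ isomer of the product (K5 = 2.1, k5 = 0.11 /min, Ea5 = 95.0 kJ/mol, ΔH5 = −52.0 kJ/mol)
    isomer of the product ⇌ starting material (k6 = 0.010 /min, Ea6 = 103 kJ/mol)
    (constants at 100 °C)

- percentages count the solid substrate that a species holds: one self-condensation product counts as two
- where a step has two of a species, its rate is k times that concentration squared, and two are used at each turn
- solid, in amounts per volume of the solution: solid substrate
- all constants are for 100 °C and move with temperature by the activation energies and enthalpies
- at the start none of the solid substrate is in solution
- what has only dissolved of solid substrate counts as not reacted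

- which flask leads in amount of target, in percent of the solid substrate charged ("all alike" within 1.5 percentage points) (spring / summer / autumn / dawn / all alike)
- how much target is there at the end, in percent of the solid substrate charged: spring
- how much target is there at the end, in percent of the solid substrate charged: summer
- how much target is there at the end, in percent of the solid substrate charged: autumn
- how much target is there at the end, in percent of the solid substrate charged: dawn

Starting material, target and isomer of the product form a ring, and solid substrate feeds it from outside. At 100 °C, where the constants stand as given, the half-lives by single steps make a ladder.

Target into isomer, forward: 6.30 min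

Isomer with starting material, both ways together: 17.6 min

Starting material into target, forward: 75.3 min

Target into over-reaction product: 151 min

Charge divided by the fastest possible dissolving rate: 191 min

In dawn the feed is slower than each turn of the ring, but its time is 2.54 times the half-life of starting material into target, a narrow margin, so the dissolved pool can lag behind equilibrium while solid still enters. At equilibrium, starting material, target and isomer stand as one to 1.4 to 2.94.

Target's part: 0.262

This is the equilibrium share, target divided by the three dissolved species together. Over-reaction and self-condensation take material out of the pool, so this reckoning puts target in dawn below 26.2 % of the charge.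

The reckoning stops there. In spring the forward half-life of target into isomer grows to 4.15 h, about as long as the run of 4.0 h, so the share at 100 °C gives no figure for that flask.

The forecast gives a figure where this reckoning gives a limit. It names dawn, because “the hot flask wins”. Its values are 1.9 % for spring, 13.6 % for summer, 10.8 % for autumn and 18 % for dawn.

The simulation gives 1.46 % for spring, 12.0 % for summer, 9.83 % for autumn and 16.7 % for dawn, so dawn leads.

In dawn at 4.00 h, target passes into isomer with a forward half-life of 0.11 h, shorter than the run of 4.0 h, and target stands at 0.243 of the dissolved pool against the equilibrium share of 0.262. In summer, still at 100 °C at the change of temperature, the pool reads 16.5 % starting material, 13.6 % target and 29.7 % isomer at 3.00 h, which puts target at 0.227 of that pool.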